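**Retrosynthetic overview**
- The triene is cut at C16=C17 (Horner–Wadsworth–Emmons with a geranyl phosphonate) and C14=C15 (Wittig). The C1 enal and the C3 alcohol come from two esters by reduction and allylic oxidation.
- The only ring (C6–C7–C8–C9–C10–C11) is closed by forming C10–C11 in an acyclic keto diene: hydrogen-atom transfer to a C11=CH2 group gives the C26 methyl and the C11 radical, which adds 6-exo to the C10 methyl ketone.
- Enabling feature: in the ring the methyl carbinol C10 is bonded directly to the quaternary C11 that carries a CH3, and the exocyclic tetrasubstituted C7=C2 alkene next to C6 lets the single C6 centre direct C10 and C11 through A(1,3) strain.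
- The acyclic precursor gets its (2Z)-enoate from syn-carbocupration/methylation of an ynoate. Its one stereocentre (C6) is C4 of (R)-limonene, kept through C10-lithiation/oxirane opening, ozonolytic opening of the ring C=C and haloform loss of the ring methyl.

Key step: step 11

Remark: atoms are named in iridal numbering (C1 = aldehyde carbon, C2 = its α-carbon with methyl C25, C3–C5 = hydroxypropyl chain with OH on C3, ring = C6 (CH), C7 (alkylidene carbon), C8, C9, C10 (carbinol, methyl C27), C11 (quaternary, methyl C26), side chain = C12–C24); compound 21 is drawn as the open hydroxy aldehyde although it should rest largely as its six-membered lactol.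

**Route**

Step 1
Reactants: 1 (R)-(+)-limonene
Product: 3 4-[(1R)-4-methylcyclohex-3-en-1-yl]pent-4-en-1-ol, via allyllithium 2 (not isolated)
Conditions: n-BuLi, TMEDA, hexane, rt; then oxirane, THF, −78 → 0 °C; H2O
Reagents that add atoms: oxirane C1CO1
Why: Allylic lithiation with n-BuLi/TMEDA should take a proton from the isopropenyl CH3 (giving the 2-substituted allyllithium whose two termini are equivalent CH2 groups), and SN2 opening of oxirane by this allyl anion adds C13 and C14 with the C14 oxygen while the ring stereocentre (future C6) is a spectator.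

Step 2
Reactants: 3 4-[(1R)-4-methylcyclohex-3-en-1-yl]pent-4-en-1-ol
Product: 4 triisopropylsilyl ether of 3
Conditions: i-Pr3SiCl, imidazole, DMF, rt
Reagents that add atoms: chlorotriisopropylsilane CC(C)[Si](Cl)(C(C)C)C(C)C
Why: Standard silyl ether formation, chosen because the TIPS ether should survive ozone, cold aqueous NaOH and mild acid.

Step 3
Reactants: 4 triisopropylsilyl ether of 3
Product: 6 (5R)-7,7-dimethoxy-5-[5-(triisopropylsilyloxy)pent-1-en-2-yl]heptan-2-one, via keto aldehyde 5 (not isolated)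
Conditions: O3 (1.0 equiv), CH2Cl2/MeOH, −78 °C; Me2S, −78 °C → rt; then p-TsOH·H2O (cat.), rt
Reagents that add atoms: ozone [O-][O+]=O; methanol CO
Why: Ozonolysis limited to one equivalent should cleave the electron-richer trisubstituted ring alkene before the 1,1-disubstituted one and open the ring without touching the stereocentre, and acid in methanol should then acetalise only the aldehyde because a methyl ketone is not ketalised appreciably without a water scavenger.

Step 4
Reactants: 6 (5R)-7,7-dimethoxy-5-[5-(triisopropylsilyloxy)pent-1-en-2-yl]heptan-2-one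
Product: 7 (4R)-6,6-dimethoxy-4-[5-(triisopropylsilyloxy)pent-1-en-2-yl]hexanoic acid
Conditions: Br2, NaOH, H2O/1,4-dioxane, 0 °C (NaOBr formed in situ); then citric acid to pH 4
Reagents that add atoms: sodium hydroxide [Na+].[OH-]
Why: The haloform reaction (exhaustive α-bromination of the CH3C(=O) group, then cleavage by hydroxide) should remove the former ring methyl as CHBr3 and leave the C3 carboxylic acid, the cold strongly basic medium sparing acetal, silyl ether and alkene.

Step 5
Reactants: 7 (4R)-6,6-dimethoxy-4-[5-(triisopropylsilyloxy)pent-1-en-2-yl]hexanoic acid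
Product: 8 tert-butyl (4R)-6,6-dimethoxy-4-[5-(triisopropylsilyloxy)pent-1-en-2-yl]hexanoate
Conditions: O-tert-butyl-N,N'-diisopropylisourea, CH2Cl2, rt
Reagents that add atoms: O-tert-butyl-N,N'-diisopropylisourea CC(C)N=C(NC(C)C)OC(C)(C)C
Why: Isourea esterification is neutral, so the acetal stays, and the tert-butyl ester should resist the organolithium and organocopper steps that follow.

Step 6
Reactants: 8 tert-butyl (4R)-6,6-dimethoxy-4-[5-(triisopropylsilyloxy)pent-1-en-2-yl]hexanoate
Product: 9 tert-butyl (4R)-6-oxo-4-[5-(triisopropylsilyloxy)pent-1-en-2-yl]hexanoate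
Conditions: AcOH/H2O/THF (3:1:1), 45 °C
Reagents that add atoms: water O
Why: Mild aqueous acid hydrolysis of the acyclic dimethyl acetal, under which tert-butyl ester and TIPS ether are stable.

Step 7
Reactants: 9 tert-butyl (4R)-6-oxo-4-[5-(triisopropylsilyloxy)pent-1-en-2-yl]hexanoate
Product: 11 tert-butyl (4S)-4-ethynyl-5-methylidene-8-(triisopropylsilyloxy)octanoate, via alkenyl nonaflate 10 (not isolated)
Conditions: C4F9SO2F (NfF), P2-Et phosphazene base (2.5 equiv), DMF, −20 °C → rt
Reagents that add atoms: none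
Why: Enol sulfonylation of the enolisable aldehyde followed by E2 loss of nonaflate (the known one-pot aldehyde-to-terminal-alkyne conversion) should make C7≡C2 without adding carbon, and because enolisation runs towards C7 the C6 centre is not part of the enolate (the descriptor changes only through CIP priorities).

Step 8
Reactants: 11 tert-butyl (4S)-4-ethynyl-5-methylidene-8-(triisopropylsilyloxy)octanoate
Product: 13 7-tert-butyl 1-methyl (4S)-4-[5-(triisopropylsilyloxy)pent-1-en-2-yl]hept-2-ynedioate, via lithium acetylide 12 (not isolated)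
Conditions: n-BuLi (1.0 equiv), THF, −78 °C; cannulated into ClCO2Me (3 equiv), THF, −78 °C
Reagents that add atoms: methyl chloroformate COC(=O)Cl
Why: Acetylide acylation, in which the sp C–H should be lithiated faster than n-BuLi attacks a tert-butyl ester at −78 °C and inverse addition to excess chloroformate should consume the acetylide before it can deprotonate the acidic C6–H of the ynoate.

Step 9
Reactants: 13 7-tert-butyl 1-methyl (4S)-4-[5-(triisopropylsilyloxy)pent-1-en-2-yl]hept-2-ynedioate; 14 2-(2-bromoethyl)-2-methyl-1,3-dioxolane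
Product: 17 7-tert-butyl 1-methyl (2Z,4S)-2-methyl-3-[2-(2-methyl-1,3-dioxolan-2-yl)ethyl]-4-[5-(triisopropylsilyloxy)pent-1-en-2-yl]hept-2-enedioate, via Grignard reagent 15 (not isolated), via alkenylcopper 16 (not isolated)
Conditions: 14, Mg, THF; CuBr·SMe2, THF, −78 °C; 13, −78 °C; then MeI, DMPU, −78 → −30 °C
Reagents that add atoms: iodomethane CI
Why: Carbocupration of the ynoate is a syn addition that puts the C8–C10 arm on C7 and copper on C2 cis to it, and alkylation of the α-(alkoxycarbonyl)alkenylcopper with MeI at low temperature with retention should give the tetrasubstituted alkene with CH3 cis to C8 and the ester cis to C6 (2Z).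

Step 10
Reactants: 17 7-tert-butyl 1-methyl (2Z,4S)-2-methyl-3-[2-(2-methyl-1,3-dioxolan-2-yl)ethyl]-4-[5-(triisopropylsilyloxy)pent-1-en-2-yl]hept-2-enedioate
Product: 18 7-tert-butyl 1-methyl (2Z,4S)-2-methyl-3-(3-oxobutyl)-4-[5-(triisopropylsilyloxy)pent-1-en-2-yl]hept-2-enedioate
Conditions: PPTS, acetone/H2O, 50 °C
Reagents that add atoms: water O
Why: Buffered acid hydrolysis of the dioxolane should free the C10 methyl ketone without moving the alkenes that flank the doubly allylic C6–H.

Step 11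
Reactants: 18 7-tert-butyl 1-methyl (2Z,4S)-2-methyl-3-(3-oxobutyl)-4-[5-(triisopropylsilyloxy)pent-1-en-2-yl]hept-2-enedioate
Product: 19 methyl (2Z)-2-[(2R,3S,4S)-2-(3-tert-butoxy-3-oxopropyl)-4-hydroxy-3,4-dimethyl-3-[3-(triisopropylsilyloxy)propyl]cyclohexylidene]propanoate
Conditions: Fe(acac)3 (0.5 equiv), PhSiH3 (2.5 equiv), EtOH, 60 °C, 0.02 M
Reagents that add atoms: none
Why: Fe(acac)3 and PhSiH3 in EtOH should form an iron hydride that transfers a hydrogen atom to the CH2 terminus of the only electron-rich, unhindered alkene (C11=C26), creating the C26 methyl and the tertiary C11 radical, which adds to the C10 ketone before the alkoxy radical is reduced by divalent iron and protonated by EtOH. The closest known reaction type is the iron-hydride (Mukaiyama-type hydrogen-atom-transfer) radical cyclisation of alkene-tethered ketones to tertiary cycloalkanols. The single ring C6–C7–C8–C9–C10–C11 closes 6-exo-trig onto the carbonyl carbon. C10 and C11 are set by the C6 centre through a chair transition state: A(1,3) strain with the ester on the exocyclic C7=C2 alkene forces the C5 arm on C6 axial, the ketone then puts its oxygen (smaller than CH3) in the pseudoaxial site syn to that arm (10S), and the bulkier silyloxypropyl arm of the planar C11 radical takes the side anti to the axial C5 arm, leaving CH3 cis to it (11S). The step needs chemoselective hydrogen-atom transfer (the tetrasubstituted electron-poor C7=C2 alkene is inert, and C1 is kept as an ester so that no aldehyde competes as radical acceptor) and cyclisation faster than reduction of the radical (high dilution), while the facial choice at C11 rests only on the size difference between CH3 and the CH2CH2CH2OTIPS arm.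

Step 12
Reactants: 19 methyl (2Z)-2-[(2R,3S,4S)-2-(3-tert-butoxy-3-oxopropyl)-4-hydroxy-3,4-dimethyl-3-[3-(triisopropylsilyloxy)propyl]cyclohexylidene]propanoate
Product: 20 methyl (2Z)-2-[(2R,3S,4S)-2-(3-tert-butoxy-3-oxopropyl)-4-hydroxy-3-(3-hydroxypropyl)-3,4-dimethylcyclohexylidene]propanoate
Conditions: Bu4NF, AcOH, THF, 0 °C → rt
Reagents that add atoms: none
Why: Fluoride desilylation, buffered with AcOH so that the γ-C–H of the enoate (C6–H) is not deprotonated.

Step 13
Reactants: 20 methyl (2Z)-2-[(2R,3S,4S)-2-(3-tert-butoxy-3-oxopropyl)-4-hydroxy-3-(3-hydroxypropyl)-3,4-dimethylcyclohexylidene]propanoate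
Product: 21 methyl (2Z)-2-[(2R,3S,4S)-2-(3-tert-butoxy-3-oxopropyl)-4-hydroxy-3,4-dimethyl-3-(3-oxopropyl)cyclohexylidene]propanoate
Conditions: (COCl)2, DMSO, CH2Cl2, −78 °C; Et3N, −78 → −20 °C
Reagents that add atoms: none
Why: Swern oxidation should convert the primary alcohol at −78 °C and the activated DMSO is destroyed before the hydroxy aldehyde closes to its lactol, which avoids over-oxidation to the lactone, while the tertiary alcohol cannot be oxidised.

Step 14
Reactants: 21 methyl (2Z)-2-[(2R,3S,4S)-2-(3-tert-butoxy-3-oxopropyl)-4-hydroxy-3,4-dimethyl-3-(3-oxopropyl)cyclohexylidene]propanoate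
Product: 22 methyl (2Z)-2-[(2R,3S,4S)-2-(3-tert-butoxy-3-oxopropyl)-4-hydroxy-3,4-dimethyl-3-[(3E)-4-methyl-5-oxopent-3-en-1-yl]cyclohexylidene]propanoate
Conditions: Ph3P=C(CH3)CHO, toluene, 90 °C
Reagents that add atoms: 2-(triphenylphosphoranylidene)propanal CC(C=O)=P(c1ccccc1)(c1ccccc1)c1ccccc1
Why: The Wittig reaction with the stabilised formyl ylide should take the open aldehyde form of the lactol and give the (E)-2-methyl enal (C14=C15), as is usual for stabilised ylides.

Step 15
Reactants: 23 geranyl bromide; 24 triethyl phosphite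
Product: 25 diethyl [(2E)-3,7-dimethylocta-2,6-dien-1-yl]phosphonate
Conditions: neat, 130 °C, EtBr distilled off
Reagents that add atoms: none
Why: Michaelis–Arbuzov reaction at the primary allylic carbon, which should keep the (E)-trisubstituted alkene.

Step 16
Reactants: 22 methyl (2Z)-2-[(2R,3S,4S)-2-(3-tert-butoxy-3-oxopropyl)-4-hydroxy-3,4-dimethyl-3-[(3E)-4-methyl-5-oxopent-3-en-1-yl]cyclohexylidene]propanoate; 25 diethyl [(2E)-3,7-dimethylocta-2,6-dien-1-yl]phosphonate
Product: 27 methyl (2Z)-2-[(2R,3S,4S)-2-(3-tert-butoxy-3-oxopropyl)-4-hydroxy-3,4-dimethyl-3-[(3E,5E,7E)-4,8,12-trimethyltrideca-3,5,7,11-tetraen-1-yl]cyclohexylidene]propanoate, via lithiated phosphonate 26 (not isolated)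
Conditions: 25 (2.5 equiv), n-BuLi (2.4 equiv), THF, −78 °C; then 22, −78 → 0 °C
Reagents that add atoms: none
Why: Horner–Wadsworth–Emmons olefination of the enal with the allylic phosphonate anion should form C16=C17 with E geometry and complete the (14E,16E,18E)-triene, the excess anion allowing for the free tertiary alcohol.

Step 17
Reactants: 27 methyl (2Z)-2-[(2R,3S,4S)-2-(3-tert-butoxy-3-oxopropyl)-4-hydroxy-3,4-dimethyl-3-[(3E,5E,7E)-4,8,12-trimethyltrideca-3,5,7,11-tetraen-1-yl]cyclohexylidene]propanoate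
Product: 28 (2Z)-2-[(2R,3S,4S)-4-hydroxy-2-(3-hydroxypropyl)-3,4-dimethyl-3-[(3E,5E,7E)-4,8,12-trimethyltrideca-3,5,7,11-tetraen-1-yl]cyclohexylidene]propan-1-ol
Conditions: i-Bu2AlH (excess), CH2Cl2, −78 → 0 °C; aq. potassium sodium tartrate
Reagents that add atoms: none
Why: Hydride reduction of both esters (methyl enoate to the allylic alcohol, tert-butyl ester to the C3 alcohol) by excess i-Bu2AlH, which should not touch the unconjugated triene.

Step 18
Reactants: 28 (2Z)-2-[(2R,3S,4S)-4-hydroxy-2-(3-hydroxypropyl)-3,4-dimethyl-3-[(3E,5E,7E)-4,8,12-trimethyltrideca-3,5,7,11-tetraen-1-yl]cyclohexylidene]propan-1-ol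
Product: 29 CNP0237252.1, (2Z)-2-[(2R,3S,4S)-4-hydroxy-2-(3-hydroxypropyl)-3,4-dimethyl-3-[(3E,5E,7E)-4,8,12-trimethyltrideca-3,5,7,11-tetraen-1-yl]cyclohexylidene]propanal
Conditions: MnO2 (activated, excess), CH2Cl2, rt
Reagents that add atoms: none
Why: MnO2 oxidation is selective for the allylic primary alcohol and should give the (2Z)-enal while the saturated primary and the tertiary alcohol stay.

**Compound list**

1 | (R)-(+)-limonene | CC1=CC[C@@H](CC1)C(C)=C | starting material
2 | allyllithium (10-lithiolimonene) | [Li]CC(=C)[C@H]1CC=C(C)CC1 | intermediate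
3 | 4-[(1R)-4-methylcyclohex-3-en-1-yl]pent-4-en-1-ol | OCCCC(=C)[C@H]1CC=C(C)CC1 | intermediate
4 | triisopropylsilyl ether of 3 | CC(C)[Si](OCCCC(=C)[C@H]1CC=C(C)CC1)(C(C)C)C(C)C | intermediate
5 | (3R)-6-oxo-3-[5-(triisopropylsilyloxy)pent-1-en-2-yl]heptanal | O=CC[C@@H](CCC(C)=O)C(=C)CCCO[Si](C(C)C)(C(C)C)C(C)C | intermediate
6 | (5R)-7,7-dimethoxy-5-[5-(triisopropylsilyloxy)pent-1-en-2-yl]heptan-2-one | COC(OC)C[C@@H](CCC(C)=O)C(=C)CCCO[Si](C(C)C)(C(C)C)C(C)C | intermediate
7 | (4R)-6,6-dimethoxy-4-[5-(triisopropylsilyloxy)pent-1-en-2-yl]hexanoic acid | COC(OC)C[C@@H](CCC(=O)O)C(=C)CCCO[Si](C(C)C)(C(C)C)C(C)C | intermediate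
8 | tert-butyl (4R)-6,6-dimethoxy-4-[5-(triisopropylsilyloxy)pent-1-en-2-yl]hexanoate | COC(OC)C[C@@H](CCC(=O)OC(C)(C)C)C(=C)CCCO[Si](C(C)C)(C(C)C)C(C)C | intermediate
9 | tert-butyl (4R)-6-oxo-4-[5-(triisopropylsilyloxy)pent-1-en-2-yl]hexanoate | O=CC[C@@H](CCC(=O)OC(C)(C)C)C(=C)CCCO[Si](C(C)C)(C(C)C)C(C)C | intermediate
10 | alkenyl nonaflate of 9 (E/Z mixture) | FC(F)(F)C(F)(F)C(F)(F)C(F)(F)S(=O)(=O)OC=C[C@@H](CCC(=O)OC(C)(C)C)C(=C)CCCO[Si](C(C)C)(C(C)C)C(C)C | intermediate
11 | tert-butyl (4S)-4-ethynyl-5-methylidene-8-(triisopropylsilyloxy)octanoate | C#C[C@@H](CCC(=O)OC(C)(C)C)C(=C)CCCO[Si](C(C)C)(C(C)C)C(C)C | intermediate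
12 | lithium acetylide of 11 | [Li]C#C[C@@H](CCC(=O)OC(C)(C)C)C(=C)CCCO[Si](C(C)C)(C(C)C)C(C)C | intermediate
13 | 7-tert-butyl 1-methyl (4S)-4-[5-(triisopropylsilyloxy)pent-1-en-2-yl]hept-2-ynedioate | COC(=O)C#C[C@@H](CCC(=O)OC(C)(C)C)C(=C)CCCO[Si](C(C)C)(C(C)C)C(C)C | intermediate
14 | 2-(2-bromoethyl)-2-methyl-1,3-dioxolane | CC1(CCBr)OCCO1 | starting material
15 | [2-(2-methyl-1,3-dioxolan-2-yl)ethyl]magnesium bromide | CC1(CC[Mg]Br)OCCO1 | intermediate
16 | alkenylcopper from syn addition to 13 (Cu on C2, cis to the C8 arm) | COC(=O)/C([Cu])=C(/CCC1(C)OCCO1)[C@@H](CCC(=O)OC(C)(C)C)C(=C)CCCO[Si](C(C)C)(C(C)C)C(C)C | intermediate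
17 | 7-tert-butyl 1-methyl (2Z,4S)-2-methyl-3-[2-(2-methyl-1,3-dioxolan-2-yl)ethyl]-4-[5-(triisopropylsilyloxy)pent-1-en-2-yl]hept-2-enedioate | COC(=O)/C(C)=C(/CCC1(C)OCCO1)[C@@H](CCC(=O)OC(C)(C)C)C(=C)CCCO[Si](C(C)C)(C(C)C)C(C)C | intermediate
18 | 7-tert-butyl 1-methyl (2Z,4S)-2-methyl-3-(3-oxobutyl)-4-[5-(triisopropylsilyloxy)pent-1-en-2-yl]hept-2-enedioate | COC(=O)/C(C)=C(/CCC(C)=O)[C@@H](CCC(=O)OC(C)(C)C)C(=C)CCCO[Si](C(C)C)(C(C)C)C(C)C | intermediate
19 | methyl (2Z)-2-[(2R,3S,4S)-2-(3-tert-butoxy-3-oxopropyl)-4-hydroxy-3,4-dimethyl-3-[3-(triisopropylsilyloxy)propyl]cyclohexylidene]propanoate | CC(C)[Si](OCCC[C@@]1(C)[C@H](CCC(=O)OC(C)(C)C)/C(=C(/C)C(=O)OC)CC[C@]1(C)O)(C(C)C)C(C)C | intermediate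
20 | methyl (2Z)-2-[(2R,3S,4S)-2-(3-tert-butoxy-3-oxopropyl)-4-hydroxy-3-(3-hydroxypropyl)-3,4-dimethylcyclohexylidene]propanoate | OCCC[C@@]1(C)[C@H](CCC(=O)OC(C)(C)C)/C(=C(/C)C(=O)OC)CC[C@]1(C)O | intermediate
21 | methyl (2Z)-2-[(2R,3S,4S)-2-(3-tert-butoxy-3-oxopropyl)-4-hydroxy-3,4-dimethyl-3-(3-oxopropyl)cyclohexylidene]propanoate | O=CCC[C@@]1(C)[C@H](CCC(=O)OC(C)(C)C)/C(=C(/C)C(=O)OC)CC[C@]1(C)O | intermediate
22 | methyl (2Z)-2-[(2R,3S,4S)-2-(3-tert-butoxy-3-oxopropyl)-4-hydroxy-3,4-dimethyl-3-[(3E)-4-methyl-5-oxopent-3-en-1-yl]cyclohexylidene]propanoate | O=C/C(C)=C/CC[C@@]1(C)[C@H](CCC(=O)OC(C)(C)C)/C(=C(/C)C(=O)OC)CC[C@]1(C)O | intermediate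
23 | geranyl bromide, (2E)-1-bromo-3,7-dimethylocta-2,6-diene | CC(C)=CCC/C(C)=C/CBr | starting material
24 | triethyl phosphite | CCOP(OCC)OCC | starting material
25 | diethyl [(2E)-3,7-dimethylocta-2,6-dien-1-yl]phosphonate | CC(C)=CCC/C(C)=C/CP(=O)(OCC)OCC | intermediate
26 | α-lithio derivative of 25 | CC(C)=CCC/C(C)=C/C([Li])P(=O)(OCC)OCC | intermediate
27 | methyl (2Z)-2-[(2R,3S,4S)-2-(3-tert-butoxy-3-oxopropyl)-4-hydroxy-3,4-dimethyl-3-[(3E,5E,7E)-4,8,12-trimethyltrideca-3,5,7,11-tetraen-1-yl]cyclohexylidene]propanoate | CC(C)=CCC/C(C)=C/C=C/C(C)=C/CC[C@@]1(C)[C@H](CCC(=O)OC(C)(C)C)/C(=C(/C)C(=O)OC)CC[C@]1(C)O | intermediate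
28 | (2Z)-2-[(2R,3S,4S)-4-hydroxy-2-(3-hydroxypropyl)-3,4-dimethyl-3-[(3E,5E,7E)-4,8,12-trimethyltrideca-3,5,7,11-tetraen-1-yl]cyclohexylidene]propan-1-ol | CC(C)=CCC/C(C)=C/C=C/C(C)=C/CC[C@@]1(C)[C@H](CCCO)/C(=C(/C)CO)CC[C@]1(C)O | intermediate
29 | CNP0237252.1, (2Z)-2-[(2R,3S,4S)-4-hydroxy-2-(3-hydroxypropyl)-3,4-dimethyl-3-[(3E,5E,7E)-4,8,12-trimethyltrideca-3,5,7,11-tetraen-1-yl]cyclohexylidene]propanal | CC(C)=CCC/C(C)=C/C=C/C(C)=C/CC[C@@]1(C)[C@H](CCCO)/C(=C(/C)C=O)CC[C@]1(C)O | target

**Step count**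

Total steps: 18. Longest linear sequence: 17 (steps 1–14 and 16–18 from limonene); step 15 is the one-step side branch.

**Steps most likely to fail**

Step 11. What may go wrong is poor facial discrimination at the planar C11 radical (CH3 against the silyloxypropyl arm), or reduction or back-transfer of the radical (plain hydrogenation, or isomerisation of the alkene into conjugation) outrunning the reversible addition to the ketone. The fallback sets out from 18 and replaces size control by oxygen–titanium bridging. The C11=C26 alkene is epoxidised (mCPBA, NaHCO3, CH2Cl2, 0 °C; the electron-poor C7=C2 alkene is inert) to the epoxide F1. Cp2TiCl (trivalent titanium, made from Cp2TiCl2 and Zn, THF, rt) opens it to the β-titanoxy C11 radical, which adds to the titanium-bound C10 ketone so that the CH2O group and the new C10–O should end cis, giving the 26-hydroxy diol F2. The primary neopentyl alcohol is then removed by Barton–McCombie-type deoxygenation: PhOC(S)Cl, pyridine, CH2Cl2 gives the O-phenyl thionocarbonate F3, and (Me3Si)3SiH, AIBN, toluene, 100 °C gives 19, where the route is rejoined.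

Step 9. What may go wrong is loss of alkene geometry in the alkenylcopper (equilibration through the allenolate) during the slow methylation, or protonation instead of alkylation. The fallback sets out from 13: the same carbocupration is quenched at −78 °C with I2, which should trap the alkenylcopper with retention as the α-iodo enoate F4. Negishi coupling (MeZnCl, Pd(PPh3)4, zerovalent palladium, THF, rt) then puts in the C25 methyl with retention and gives 17, where the route is rejoined.

Step 7. What may go wrong is elimination of the alkenyl nonaflate towards the allene, or base-induced proton migration at the propargylic and allylic C6–H with loss of the stereocentre. The fallback sets out from 9 and swaps dehydration for one-carbon degradation and homologation. TBSOTf, Et3N, CH2Cl2 gives the silyl enol ether F5. Ozonolysis of this most electron-rich alkene (1 equiv O3, CH2Cl2, −78 °C; Me2S) gives the nor-aldehyde F6. The Ohira–Bestmann reaction (dimethyl (1-diazo-2-oxopropyl)phosphonate, K2CO3, MeOH, 0 °C) converts it into the alkyne 11, where the route is rejoined.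

Further compounds
F1 | step 11 | 7-tert-butyl 1-methyl (2Z,4R)-2-methyl-3-(3-oxobutyl)-4-{2-[3-(triisopropylsilyloxy)propyl]oxiran-2-yl}hept-2-enedioate (both epoxide epimers) | COC(=O)/C(C)=C(/CCC(C)=O)[C@@H](CCC(=O)OC(C)(C)C)C1(CCCO[Si](C(C)C)(C(C)C)C(C)C)CO1
F2 | step 11 | 26-hydroxy analogue of 19: methyl (2Z)-2-[(2R,3S,4S)-2-(3-tert-butoxy-3-oxopropyl)-4-hydroxy-3-(hydroxymethyl)-4-methyl-3-[3-(triisopropylsilyloxy)propyl]cyclohexylidene]propanoate | CC(C)[Si](OCCC[C@@]1(CO)[C@H](CCC(=O)OC(C)(C)C)/C(=C(/C)C(=O)OC)CC[C@]1(C)O)(C(C)C)C(C)C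
F3 | step 11 | O-phenyl thionocarbonate of the primary alcohol of F2 | CC(C)[Si](OCCC[C@@]1(COC(=S)Oc2ccccc2)[C@H](CCC(=O)OC(C)(C)C)/C(=C(/C)C(=O)OC)CC[C@]1(C)O)(C(C)C)C(C)C
F4 | step 9 | 7-tert-butyl 1-methyl (4S)-2-iodo-3-[2-(2-methyl-1,3-dioxolan-2-yl)ethyl]-4-[5-(triisopropylsilyloxy)pent-1-en-2-yl]hept-2-enedioate (iodine cis to the C8 arm) | COC(=O)/C(I)=C(/CCC1(C)OCCO1)[C@@H](CCC(=O)OC(C)(C)C)C(=C)CCCO[Si](C(C)C)(C(C)C)C(C)C
F5 | step 7 | tert-butyldimethylsilyl enol ether of 9 (E/Z mixture) | CC(C)(C)[Si](C)(C)OC=C[C@@H](CCC(=O)OC(C)(C)C)C(=C)CCCO[Si](C(C)C)(C(C)C)C(C)C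
F6 | step 7 | tert-butyl (4S)-4-formyl-5-methylidene-8-(triisopropylsilyloxy)octanoate | O=C[C@@H](CCC(=O)OC(C)(C)C)C(=C)CCCO[Si](C(C)C)(C(C)C)C(C)C
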